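The constants come from no measurement; no experiment stands behind them.

all flasks: protic impurity 10.0 mM; time 3.0 min
- spring: starting material 20 mM; reagent 1.50 equiv; everything together at the start
- noon: starting material 20 mM; reagent 1.50 equiv (fed, over 40 s); all else is in the flask from the start; the feed brings no volume worth counting
- summer: starting material 20 mM (fed, over 40 s); reagent 1.50 equiv; all else is in the flask from the start; the feed brings no volume worth counting

    starting material + tautomer → side product (k1 = 0.70 M⁻¹ s⁻¹)
    starting material ⇌ tautomer (K2 = 4.0, k2 = 0.12 s⁻¹)
    2 reagent → homo dimer (k3 = 0.60 M⁻¹ s⁻¹)
    reagent + tautomer → target (k4 = 1.0 M⁻¹ s⁻¹)
    starting material + reagent → isomer of the product (k5 = 0.82 M⁻¹ s⁻¹)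
    starting material + protic impurity → quenched substrate (k6 = 0.87 M⁻¹ s⁻¹)

- percent here means starting material units held: one side product counts as two
- where a step has two of a species, its rate is k times that concentration squared, and two are used at each turn
- run time (spring): 3.0 min

- the flask that comes out highest in amount of target, in percent of the starting material charged, or "all alike" when all lie within 1.5 percentage points (spring / noon / summer / all alike)
- target at the end, in percent of the starting material charged, spring
- target at the end, in percent of the starting material charged, noon
- target at the end, in percent of the starting material charged, summer

In its first instant the spring flask cannot make target: the step to target needs tautomer, and none was charged. Reagent can then go to isomer of the product or to homo dimer, so I followed the run slowly. Starting material relaxes towards tautomer at a combined rate λ (forward plus back) of 0.150 s⁻¹, a half-life of 4.62 s. That is shorter than the 0.39 min that tautomer has against reagent as charged, so the equilibrium forms first.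

I integrated the starting material standing above its equilibrium level in closed form, with reagent held at its charge. This gives T, the isomer paid while the equilibrium forms: 13.1% of the charge in spring. With reagent fed steadily over 40 s in noon, the same integral is T/(λ·40 s), or 2.19%, less than in spring.

Once the equilibrium stands, tautomer and starting material keep a fixed ratio, so reagent divides between them in a fixed way. I call this S, the target made per isomer made while the equilibrium stands (a selectivity factor): 4.88.

What matters next in spring is the dimer: as charged, with tautomer at its equilibrium share, reagent goes to dimer at twice the rate at which it goes to tautomer. I therefore put noon above spring. Summer, with its reagent fully charged while starting material arrives over 40 s, I put lowest, without a figure.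

The forecast named noon: 37% for spring (33% to 41%), 43% for noon (38% to 48%) and 31% for summer (27% to 36%). Its grounds: “Feeding reagent keeps its level low while the tautomer builds up”. It gave yields where my reckoning gave an order.

The flask gave 37.9% in spring, 44.4% in noon and 31.1% in summer, so noon came highest, and each figure lay inside the forecast's range. Noon ended with 10.5% isomer of the product. Noon's fed integral T/(λ·40 s) plus noon's target divided by S gives 11.3%.

In the neighbour, summer left until 12 min, the 5.79% of reagent standing at 3.00 min equals 8.68% of the starting material charge. Split by S, it takes target to 38.3% if all of it reacts and none of it dimerises. The neighbour read 35.8% target and 14.1% isomer of the product, a gain of 5.12 target per isomer.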